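## Retrosynthetic overview
1. Target ⇒ spiro-activated cyclopropane. The p-menthane ring is closed last (C1'–C6' bond, geranyl numbering) when the C6'=C7' alkene attacks the cyclopropane CH2; loss of H+ then gives the isopropenyl group.
2. Spirocyclopropane ⇒ 4-(2',3'-epoxygeranyl) dienone. Ring carbon C4 opens the epoxide at C2' (3-exo-tet, inversion). Together the two events move the nucleus from C1' to C2' and give the cis OH/nucleus relationship, which SN2 opening of limonene oxide cannot give.
3. Epoxygeranyl dienone ⇒ gem-diprenyl dienone + epoxygeranyl iodide. One Sharpless epoxidation of geraniol is the only source of chirality.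
4. gem-Diprenyl dienone ⇒ phloroglucinol + isobutyryl chloride + 2 prenyl bromide (Friedel–Crafts acylation, dearomative C,C-diprenylation).
5. Ring order: six-membered nucleus (bought aromatic, then dearomatised) → oxirane → cyclopropane → cyclohexane. The oxirane and cyclopropane are consumed.

Assumption: the presumed biosynthesis is 2',3'-epoxidation of the C-geranylated nucleus, participation of the nucleus (phenonium-like spirocyclopropane), then alpha-terpinyl-type closure; every enolised tricarbonyl compound is drawn as one tautomer of a fast equilibrium.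

Locants: nucleus C1 (C=O), C2 (acyl), C3 (OH), C4 (free CH or terpene), C5 (OH), C6 (gem-diprenyl). The terpene carbons are C1'–C8'.

## Route

Step 1
Reactants: 1 phloroglucinol; 2 isobutyryl chloride
Product: 3 phlorisobutyrophenone
Conditions: AlCl3 (3.5 equiv), CH2Cl2–PhNO2, 0 → 45 °C; ice/1 M HCl
Reagents that add atoms: none
Why: Friedel–Crafts C-acylation of a very electron-rich arene, in which the chelated acyl group deactivates the ring enough to stop at monoacylation, and no stereocentre is formed.

Step 2
Reactants: 3 phlorisobutyrophenone; 4 prenyl bromide (2.05 equiv)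
Product: 5 gem-diprenyl dienone (3,5-dihydroxy-2-isobutyryl-6,6-diprenylcyclohexa-2,4-dien-1-one)
Conditions: KOH (3.0 equiv), H2O, 0 °C → rt; 1 M HCl; chromatography (removes the 3,5-diprenyl isomer and colupulone)
Reagents that add atoms: none
Why: Alkylative dearomatisation, in which water hydrogen-bonds the phenolate oxygens so that carbon is alkylated, the already prenylated carbon of the mono-adduct is the most electron-rich site so the second prenyl group enters geminally, and the product is parked as the poorly nucleophilic anion of a vinylogous acid, with no stereocentre formed.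

Step 3
Reactants: 6 geraniol
Product: 7 (2R,3R)-2,3-epoxygeraniol
Conditions: Ti(OiPr)4 (5 mol %), D-(−)-diisopropyl tartrate (7 mol %), t-BuOOH (1.5 equiv, decane), 4 Å MS, CH2Cl2, −20 °C
Reagents that add atoms: tert-butyl hydroperoxide, CC(C)(C)OO
Why: Katsuki–Sharpless asymmetric epoxidation, in which the titanium tartrate binds the allylic alcohol so that only the 2,3-alkene reacts, and the D-(−)-tartrate delivers oxygen to the face giving the (2R,3R)-epoxide (about 95% ee), which fixes the final carbinol carbon C3' as R and sets the C2' centre that is inverted later.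

Step 4
Reactants: 7 (2R,3R)-2,3-epoxygeraniol
Product: 8 (2S,3R)-2,3-epoxygeranyl iodide
Conditions: I2, PPh3, imidazole, CH2Cl2, 0 °C, dark
Reagents that add atoms: iodine, [I][I]
Why: Appel-type (Garegg–Samuelsson) iodination, an SN2 displacement of the alkoxyphosphonium group at the primary carbon under buffered conditions that leaves the epoxide and both centres untouched, the C2 descriptor changing from R to S by priority only.

Step 5
Reactants: 5 gem-diprenyl dienone; 8 (2S,3R)-2,3-epoxygeranyl iodide
Product: 10 spirocyclopropyl carbinol (7-isobutyryl-5,5-diprenylspiro[2.5]octane-4,6,8-trione core; cyclopropane CH R; carbinol C R), via C4-epoxygeranyl dienone 9 (not isolated)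
Conditions: 5, LiN(SiMe3)2 (2.1 equiv), THF–DMPU 6:1, −78 °C; 8 (1.1 equiv), −78 → 0 °C; LiN(SiMe3)2 (1.0 equiv), 0 °C → rt; 1 M HCl to pH 5, 0 °C
Reagents that add atoms: none
Why: Proposed new method: the dilithio dienolate of 5 is alkylated at its only free ring carbon C4 by the soft primary iodide, and the re-formed enolate of 9, whose side chain is held perpendicular to the ring by the two flanking oxygens, attacks the less hindered epoxide carbon C2' from the rear in a 3-exo-tet closure with clean inversion (C2' is R by changed priorities, C3' stays R) while lithium ties up the enolate oxygens and activates the epoxide, the closest known reaction types being the malonate–epichlorohydrin cyclopropanation, the base-induced closure of gamma,delta-epoxy enolates to cyclopropyl carbinols and the C,C-dialkylation of cyclohexane-1,3-diones with 1,2-dielectrophiles to spiro[2.5]octane-4,8-diones.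

Step 6
Reactants: 10 spirocyclopropyl carbinol
Product: 13 target (1R,2R,4S in p-menthane numbering), via bis-silyl spirocyclopropane 11 (not isolated), via tris-silyl cyclisation product 12 (not isolated)
Conditions: Me3SiOTf (4 equiv), 2,6-di-tert-butyl-4-methylpyridine (4.5 equiv), CH2Cl2, −78 → −30 °C; then aq citric acid (cat.), THF, 0 °C
Reagents that add atoms: none
Why: Proposed new method: silylation first caps the carbinol and the enol (no hemiketal, no ether closure, no free acid), Me3SiOTf then converts one of the two carbonyl groups held by the spiro junction in the bisected, best-overlapping geometry into a silyloxocarbenium ion, and the C6'=C7' alkene opens the cyclopropane by SN2-type attack on the unhindered CH2 (C1') rather than on the neopentyl-like, beta-oxygenated C2', so the nucleus ends on C2' with retention there; back-side attack makes C6'···C1'–C2'–C4 antiperiplanar, which places the nucleus equatorial in a chair whose equatorial CH3 and axial OSiMe3 are fixed by the epoxide-derived centres and whose developing 2-propyl cation takes the third equatorial site, setting C6' (p-menthane C4) as S before a methyl proton is lost to give the isopropenyl group, the closest known reaction types being Stork-type olefin participation in the Lewis-acid opening of acylcyclopropanes, homoconjugate addition to spiro-activated cyclopropanes and the least-substituted-carbon opening of duocarmycin-type spirocyclopropyl dienones, combined with an alpha-terpinyl-type cation–olefin cyclisation.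

## Compound list
1 | phloroglucinol (benzene-1,3,5-triol) | Oc1cc(O)cc(O)c1 | starting material
2 | isobutyryl chloride | CC(C)C(=O)Cl | starting material
3 | phlorisobutyrophenone, 2-methyl-1-(2,4,6-trihydroxyphenyl)propan-1-one | CC(C)C(=O)c1c(O)cc(O)cc1O | intermediate
4 | prenyl bromide, 1-bromo-3-methylbut-2-ene | CC(C)=CCBr | starting material
5 | 3,5-dihydroxy-2-isobutyryl-6,6-diprenylcyclohexa-2,4-dien-1-one (C4–H free) | CC(C)C(=O)C1=C(O)C=C(O)C(CC=C(C)C)(CC=C(C)C)C1=O | intermediate
6 | geraniol, (E)-3,7-dimethylocta-2,6-dien-1-ol | CC(C)=CCC/C(C)=C/CO | starting material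
7 | (2R,3R)-2,3-epoxygeraniol (CH2OH and CH3 cis on the oxirane) | OC[C@H]1O[C@]1(C)CCC=C(C)C | intermediate
8 | (2S,3R)-2,3-epoxygeranyl iodide (same spatial arrangement as 7) | IC[C@H]1O[C@]1(C)CCC=C(C)C | intermediate
9 | 4-[(2R,3R)-2,3-epoxygeranyl]-3,5-dihydroxy-2-isobutyryl-6,6-diprenylcyclohexa-2,4-dien-1-one | CC(C)C(=O)C1=C(O)C(C[C@H]2O[C@]2(C)CCC=C(C)C)=C(O)C(CC=C(C)C)(CC=C(C)C)C1=O | intermediate
10 | (1R)-1-[(2R)-2-hydroxy-6-methylhept-5-en-2-yl]-7-isobutyryl-5,5-diprenylspiro[2.5]octane-4,6,8-trione, 6-enol; either spiro epimer, both converge in step 6 | CC(C)C(=O)C1=C(O)C(CC=C(C)C)(CC=C(C)C)C(=O)C2(C[C@H]2[C@](C)(O)CCC=C(C)C)C1=O | intermediate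
11 | bis(trimethylsilyl) derivative of 10 (carbinol O and enol O silylated) | CC(C)C(=O)C1=C(O[Si](C)(C)C)C(CC=C(C)C)(CC=C(C)C)C(=O)C2(C[C@H]2[C@](C)(O[Si](C)(C)C)CCC=C(C)C)C1=O | intermediate
12 | tris(trimethylsilyl) derivative of 13 (carbinol O and two enol O silylated) | C=C(C)[C@H]1CC[C@@](C)(O[Si](C)(C)C)[C@@H](C2=C(O[Si](C)(C)C)C(CC=C(C)C)(CC=C(C)C)C(O[Si](C)(C)C)=C(C(=O)C(C)C)C2=O)C1 | intermediate
13 | 3,5-dihydroxy-4-[(1R,2R,5S)-2-hydroxy-2-methyl-5-(prop-1-en-2-yl)cyclohexyl]-2-isobutyryl-6,6-diprenylcyclohexa-2,4-dien-1-one (OH axial; nucleus, CH3 and isopropenyl equatorial; OH, nucleus and isopropenyl all cis) | C=C(C)[C@H]1CC[C@@](C)(O)[C@@H](C2=C(O)C(CC=C(C)C)(CC=C(C)C)C(=O)C(C(=O)C(C)C)=C2O)C1 | target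

## Step count and risks
Total steps: 6. Longest linear sequence: 4 (1 → 3 → 5 → 10 → 13, or 6 → 7 → 8 → 10 → 13).

**Step 5 is most at risk.** The enolate oxygens flanking C4 can be alkylated by 8. In 9 they can also open the epoxide at C2' in a 5-exo mode to a 2-substituted dihydrofuran, which is a thermodynamic sink, and the lithium alkoxide of 10 can revert. The fallback sets out from 8 and comes back at 10. It reverses the order of the two C–C bond formations, so that the closing event expels a soft, irreversible leaving group from a primary carbon. First 8 is quaternised with tetrahydrothiophene (acetone, rt) to S-[(2S,3R)-2,3-epoxygeranyl]tetrahydrothiophenium iodide F1. K2CO3 in EtOAc then isomerises it by E1cB opening of the epoxide to the (E)-gamma-hydroxyvinylsulfonium iodide F2. Compound 5 adds through C4 to C2' in a Michael fashion to give the sulfonium adduct F3, and the enolate of F3 displaces tetrahydrothiophene from C1' (3-exo-tet) to give 10. This follows the vinylsulfonium spirocyclopropanation of cyclohexane-1,3-diones. The price is that C2' is set by 1,2-induction from the C3' carbinol instead of by inversion, so the C2' epimer has to be removed by chromatography.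

**Step 6 is second.** The alkene may attack C2' instead and give the cyclopentylmethyl isomer. The cation may lose the ring proton (isopropylidene isomer) or be trapped by the oxygen on p-menthane C1 (cineole-type ether). The fallback sets out from 11 and comes back at 12, and it replaces the cationic closure by a radical one. Me3SiI (CH2Cl2, −78 °C) opens 11 at the unhindered CH2 to the tris-silyl primary iodide F4, which is the known gamma-iodo silyl enol ether formation from cyclopropyl ketones. Co(dmgH)2(py)Cl (10 mol %), i-Pr2NEt, blue light and MeCN then generate the primary radical, which closes 6-exo-trig through the same all-equatorial chair. The cobalt catalyst removes a hydrogen atom from the less hindered methyl group of the tertiary radical, which gives 12 with the isopropenyl group.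

**Step 2 is third.** The second prenyl group can enter at the other free carbon (3,5-diprenyl isomer, which goes on to colupulone), so the yield of 5 may be low. The fallback sets out from 3 and comes back at 5, and it uses bromine as a traceless blocking group. NBS (1.0 equiv, MeCN, 0 °C) gives 3-bromophlorisobutyrophenone F5. The same aqueous KOH prenylation can then occur only at the single free carbon and gives the 4-bromo gem-diprenyl dienone F6. Aqueous Na2SO3 removes the positive bromine from the 1,3-dicarbonyl carbon to give 5.

## Further compounds
F1 | step 5 | S-[(2S,3R)-2,3-epoxygeranyl]tetrahydrothiophenium iodide | C1CC[S+](C1)C[C@H]2O[C@]2(C)CCC=C(C)C.[I-]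
F2 | step 5 | (E)-gamma-hydroxyvinylsulfonium iodide, (E)-[(3R)-3-hydroxy-3,7-dimethylocta-1,6-dien-1-yl]tetrahydrothiophenium iodide | C1CC[S+](C1)/C=C/[C@](C)(O)CCC=C(C)C.[I-]
F3 | step 5 | sulfonium adduct, 4-[(2R,3R)-3-hydroxy-3,7-dimethyl-1-(tetrahydrothiophenium-1-yl)oct-6-en-2-yl] derivative of 5, iodide | CC(C)C(=O)C1=C(O)C([C@@H](C[S+]2CCCC2)[C@](C)(O)CCC=C(C)C)=C(O)C(CC=C(C)C)(CC=C(C)C)C1=O.[I-]
F4 | step 6 | tris-silyl primary iodide, 4-[(2R,3R)-1-iodo-3,7-dimethyl-3-(trimethylsilyloxy)oct-6-en-2-yl] nucleus with two enol silyl ethers | CC(C)C(=O)C1=C(O[Si](C)(C)C)C(CC=C(C)C)(CC=C(C)C)C(O[Si](C)(C)C)=C([C@@H](CI)[C@](C)(O[Si](C)(C)C)CCC=C(C)C)C1=O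
F5 | step 2 | 3-bromophlorisobutyrophenone | CC(C)C(=O)c1c(O)cc(O)c(Br)c1O
F6 | step 2 | 4-bromo gem-diprenyl dienone, 4-bromo-3,5-dihydroxy-2-isobutyryl-6,6-diprenylcyclohexa-2,4-dien-1-one | CC(C)C(=O)C1=C(O)C(Br)=C(O)C(CC=C(C)C)(CC=C(C)C)C1=O
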